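The cyclohexene ring A is disconnected across two opposite bonds, C1–C14 and the tetrasubstituted alkene C11=C12 that it shares with the butenolide (numbering below). This uncovers a hidden symmetry: C2–C1–C15(Me2)–C11–C10 is 3,3-dimethylglutaraldehyde and C14–C13–C12–C18 is methyl 2-oxobut-3-enoate. One amine-catalysed Michael/aldol-condensation cascade (formal [3+3]) desymmetrises the dialdehyde, closes ring A, sets C1 and leaves the C10 aldehyde cis to the C18 ester, ready for the butenolide. C10 and C6 are then set by catalyst-controlled boronate additions, and the twelve-membered ring is closed last by an intramolecular B-alkyl Suzuki coupling (C3–C4).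

Key step: step 3

Numbering used (read along the target SMILES): C20=C4, C3, C2, C1(H), C14, C13, C12, C11, C10(H)(O), C9, C8(C19), C7, C6(OAc), C5; lactone carbonyl C18; gem-dimethyl carbon C15. The target is (1R,6S,10R).

Assumption: boronates 9 and 15, the prolinol silyl ether and both enantiomers of TRIP (3,3'-bis(2,4,6-triisopropylphenyl)-1,1'-binaphthyl-2,2'-diyl hydrogen phosphate) are taken as purchasable reagents. The sense of induction of TRIP is taken from its behaviour with aryl and alkenyl aldehydes (R acid, Re face).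

Step 1
Reactants: 1 3,3-dimethylpentane-1,5-diol
Product: 2 3,3-dimethylpentanedial
Conditions: (COCl)2, DMSO, CH2Cl2, −78 °C; Et3N, −78 °C to rt
Reagents that add atoms: none
Why: Swern oxidation should convert both primary alcohols to aldehydes without over-oxidation; no stereocentre is involved.

Step 2
Reactants: 3 methyl 2-hydroxybut-3-enoate (racemic)
Product: 4 methyl 2-oxobut-3-enoate
Conditions: Dess–Martin periodinane (1.1 equiv), CH2Cl2, 0 °C to rt; filtered cold solution used at once
Reagents that add atoms: none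
Why: Dess–Martin oxidation of the allylic alcohol should give the vinyl keto ester under neutral conditions, and immediate use avoids its dimerisation by hetero-Diels–Alder reaction.

Step 3
Reactants: 2 3,3-dimethylpentanedial (2.5 equiv); 4 methyl 2-oxobut-3-enoate
Product: 7 methyl (4R)-2,4-diformyl-3,3-dimethylcyclohex-1-ene-1-carboxylate, via keto dialdehyde 5 (not isolated), via hydroxy aldol adduct 6 (not isolated)
Conditions: (R)-2-[diphenyl(trimethylsilyloxy)methyl]pyrrolidine (20 mol %), PhCO2H (20 mol %), toluene, −20 °C to rt, slow addition of 4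
Reagents that add atoms: none
Why: The secondary amine condenses with one formyl group of 2 to the (E)-enamine, whose α-carbon (C1) adds to the vinyl terminus C14 of 4 on the face not shielded by the CPh2(OSiMe3) group, so the catalyst sets C1 (R); after turnover the amine forms the enamine of the remaining unbranched aldehyde, C11 attacks the very electrophilic keto ester carbonyl C12, and loss of water through the enamine/iminium gives the conjugated C11=C12 bond. The closest known reaction type is the amine-catalysed Michael/aldol-condensation domino of aldehydes with enones (formal [3+3] carbo-annulation). Ring A closes in the aldol event by a 6-(enolexo)-exo-trig addition, and C1 is the only new stereocentre that survives, because the two transient centres of 6 are erased by dehydration. The step needs mono-addition, which the excess of 2 and slow addition of 4 should secure, and the right aldol regiochemistry, which follows because only aldehydes form enamines with this amine, the keto ester is the best acceptor, and the other closures would need a four-membered ring or enolisation of the keto ester. Configuration at C1 should hold because the α-branched aldehyde of 7, flanked by the quaternary C15, condenses only slowly with the bulky catalyst.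

Step 4
Reactants: 7 methyl (4R)-2,4-diformyl-3,3-dimethylcyclohex-1-ene-1-carboxylate
Product: 8 methyl (4S)-4-ethenyl-2-formyl-3,3-dimethylcyclohex-1-ene-1-carboxylate
Conditions: Ph3PCH3Br (1.1 equiv), KN(SiMe3)2 (1.05 equiv), THF, 0 °C; then 7, −78 to −30 °C
Reagents that add atoms: methyltriphenylphosphonium bromide, C[P+](c1ccccc1)(c1ccccc1)c1ccccc1.[Br-] (source of methylenetriphenylphosphorane, C=P(c1ccccc1)(c1ccccc1)c1ccccc1)
Why: Wittig methylenation should take the saturated C2 aldehyde in preference to the conjugated C10 aldehyde, which sits on a tetrasubstituted alkene between CMe2 and the ester, and the low temperature should prevent epimerisation at C1 (the descriptor changes to S only through the priority rules).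

Step 5
Reactants: 8 methyl (4S)-4-ethenyl-2-formyl-3,3-dimethylcyclohex-1-ene-1-carboxylate; 9 4,4,5,5-tetramethyl-2-(propa-1,2-dien-1-yl)-1,3,2-dioxaborolane
Product: 11 (3R,5S)-5-ethenyl-4,4-dimethyl-3-(prop-2-yn-1-yl)-4,5,6,7-tetrahydro-2-benzofuran-1(3H)-one, via homopropargylic alcohol 10 (not isolated)
Conditions: 9 (1.5 equiv), (R)-TRIP (10 mol %), 4 Å MS, toluene, 0 °C to rt; aqueous work-up, then PPTS (cat.), CH2Cl2, rt
Reagents that add atoms: none
Why: Chiral phosphoric acid-catalysed propargylation through a closed six-membered transition state should deliver C9 to the Re face of the C10 aldehyde (R acid, 10R), and the new hydroxyl then closes onto the cis ester by lactonisation to give the butenolide.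

Step 6
Reactants: 11 (3R,5S)-5-ethenyl-4,4-dimethyl-3-(prop-2-yn-1-yl)-4,5,6,7-tetrahydro-2-benzofuran-1(3H)-one
Product: 13 (3R,5S)-5-ethenyl-3-[(2E)-3-iodo-2-methylprop-2-en-1-yl]-4,4-dimethyl-4,5,6,7-tetrahydro-2-benzofuran-1(3H)-one, via alkenylalane 12 (not isolated)
Conditions: AlMe3 (3 equiv), Cp2ZrCl2 (0.3 equiv), H2O (1.5 equiv), CH2Cl2, −30 °C; then I2, THF, −30 to 0 °C
Reagents that add atoms: trimethylaluminium, C[Al](C)C; iodine, II
Why: Negishi zirconium-catalysed carboalumination adds methyl and aluminium syn across the terminal alkyne with methyl on the internal carbon, and iodinolysis with retention should fix the C7=C8 E geometry; the low-temperature water-accelerated variant is chosen to spare the lactone.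

Step 7
Reactants: 13 (3R,5S)-5-ethenyl-3-[(2E)-3-iodo-2-methylprop-2-en-1-yl]-4,4-dimethyl-4,5,6,7-tetrahydro-2-benzofuran-1(3H)-one
Product: 14 (2E)-4-[(3R,5S)-5-ethenyl-4,4-dimethyl-1-oxo-1,3,4,5,6,7-hexahydro-2-benzofuran-3-yl]-3-methylbut-2-enal
Conditions: Pd(PPh3)4 (5 mol %), CO (1 atm), Bu3SnH (1.1 equiv, slow addition), THF, 50 °C
Reagents that add atoms: carbon monoxide, [C-]#[O+]
Why: Palladium-catalysed reductive carbonylation (formylation) of the alkenyl iodide should give the enal with retention of the E geometry, slow addition of the hydride suppressing simple reduction.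

Step 8
Reactants: 14 (2E)-4-[(3R,5S)-5-ethenyl-4,4-dimethyl-1-oxo-1,3,4,5,6,7-hexahydro-2-benzofuran-3-yl]-3-methylbut-2-enal; 15 2-(2-bromoprop-2-en-1-yl)-4,4,5,5-tetramethyl-1,3,2-dioxaborolane
Product: 16 (3R,5S)-3-[(2E,4S)-6-bromo-4-hydroxy-2-methylhepta-2,6-dien-1-yl]-5-ethenyl-4,4-dimethyl-4,5,6,7-tetrahydro-2-benzofuran-1(3H)-one
Conditions: 15 (1.5 equiv), (S)-TRIP (10 mol %), 4 Å MS, toluene, −30 °C to rt
Reagents that add atoms: none
Why: Chiral phosphoric acid-catalysed allylboration (1,2-addition to the enal through a chair transition state) should add the 2-bromoallyl group to the Si face of the C6 aldehyde (S acid, 6S), independent of the remote centres.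

Step 9
Reactants: 16 (3R,5S)-3-[(2E,4S)-6-bromo-4-hydroxy-2-methylhepta-2,6-dien-1-yl]-5-ethenyl-4,4-dimethyl-4,5,6,7-tetrahydro-2-benzofuran-1(3H)-one
Product: 18 (1R,6S,10R)-6-hydroxyverticilla-4(20),7E,11-trien-18,10-olide (the deacetyl target), via bis-borane 17 (not isolated)
Conditions: 9-BBN (2.5 equiv), THF, 0 °C to rt; then syringe-pump addition to Pd(dppf)Cl2 (20 mol %), AsPh3 (40 mol %), Cs2CO3 (3 equiv), DMF/THF/H2O, 50 °C, 1 mM
Reagents that add atoms: none
Why: 9-BBN should hydroborate only the monosubstituted vinyl group (anti-Markovnikov; the free hydroxyl is borylated and released again in the aqueous base), and intramolecular B-alkyl Suzuki–Miyaura coupling with the 2-bromoalkene under high dilution should form C3–C4 and close the twelve-membered ring with the exocyclic methylene in place.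

Step 10
Reactants: 18 (1R,6S,10R)-6-hydroxyverticilla-4(20),7E,11-trien-18,10-olide
Product: 19 (1R,6S,10R)-6-acetoxyverticilla-4(20),7E,11-trien-18,10-olide (target)
Conditions: Ac2O, pyridine, DMAP (cat.), CH2Cl2, 0 °C to rt
Reagents that add atoms: acetic anhydride, CC(=O)OC(C)=O
Why: Acylation of the secondary allylic alcohol with retention at C6 should give the target; the mild base should not enolise the butenolide at C10.

Compound list
1 | 3,3-dimethylpentane-1,5-diol | OCCC(C)(C)CCO | starting material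
2 | 3,3-dimethylpentanedial | O=CCC(C)(C)CC=O | intermediate
3 | methyl 2-hydroxybut-3-enoate (racemic) | C=CC(O)C(=O)OC | starting material
4 | methyl 2-oxobut-3-enoate | C=CC(=O)C(=O)OC | intermediate
5 | methyl (5R)-5-formyl-6,6-dimethyl-2,8-dioxooctanoate | O=CCC(C)(C)[C@H](C=O)CCC(=O)C(=O)OC | intermediate (not isolated)
6 | methyl (4R)-2,4-diformyl-1-hydroxy-3,3-dimethylcyclohexane-1-carboxylate (mixture at C1 and C2 of the ring) | O=C[C@@H]1CCC(O)(C(=O)OC)C(C=O)C1(C)C | intermediate (not isolated)
7 | methyl (4R)-2,4-diformyl-3,3-dimethylcyclohex-1-ene-1-carboxylate | O=C[C@@H]1CCC(C(=O)OC)=C(C=O)C1(C)C | intermediate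
8 | methyl (4S)-4-ethenyl-2-formyl-3,3-dimethylcyclohex-1-ene-1-carboxylate | C=C[C@@H]1CCC(C(=O)OC)=C(C=O)C1(C)C | intermediate
9 | 4,4,5,5-tetramethyl-2-(propa-1,2-dien-1-yl)-1,3,2-dioxaborolane | C=C=CB1OC(C)(C)C(C)(C)O1 | starting material
10 | methyl (4S)-4-ethenyl-2-[(1R)-1-hydroxybut-3-yn-1-yl]-3,3-dimethylcyclohex-1-ene-1-carboxylate | C=C[C@@H]1CCC(C(=O)OC)=C([C@H](O)CC#C)C1(C)C | intermediate (not isolated)
11 | (3R,5S)-5-ethenyl-4,4-dimethyl-3-(prop-2-yn-1-yl)-4,5,6,7-tetrahydro-2-benzofuran-1(3H)-one | C=C[C@@H]1CCC2=C([C@@H](CC#C)OC2=O)C1(C)C | intermediate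
12 | dimethyl{(1E)-3-[(3R,5S)-5-ethenyl-4,4-dimethyl-1-oxo-1,3,4,5,6,7-hexahydro-2-benzofuran-3-yl]-2-methylprop-1-en-1-yl}alumane | C=C[C@@H]1CCC2=C([C@@H](C/C(C)=C/[Al](C)C)OC2=O)C1(C)C | intermediate (not isolated)
13 | (3R,5S)-5-ethenyl-3-[(2E)-3-iodo-2-methylprop-2-en-1-yl]-4,4-dimethyl-4,5,6,7-tetrahydro-2-benzofuran-1(3H)-one | C=C[C@@H]1CCC2=C([C@@H](C/C(C)=C/I)OC2=O)C1(C)C | intermediate
14 | (2E)-4-[(3R,5S)-5-ethenyl-4,4-dimethyl-1-oxo-1,3,4,5,6,7-hexahydro-2-benzofuran-3-yl]-3-methylbut-2-enal | C=C[C@@H]1CCC2=C([C@@H](C/C(C)=C/C=O)OC2=O)C1(C)C | intermediate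
15 | 2-(2-bromoprop-2-en-1-yl)-4,4,5,5-tetramethyl-1,3,2-dioxaborolane | C=C(Br)CB1OC(C)(C)C(C)(C)O1 | starting material
16 | (3R,5S)-3-[(2E,4S)-6-bromo-4-hydroxy-2-methylhepta-2,6-dien-1-yl]-5-ethenyl-4,4-dimethyl-4,5,6,7-tetrahydro-2-benzofuran-1(3H)-one | C=C[C@@H]1CCC2=C([C@@H](C/C(C)=C/[C@@H](O)CC(Br)=C)OC2=O)C1(C)C | intermediate
17 | bis(9-BBN) derivative of 16: 9-borabicyclo[3.3.1]nonan-9-yl on the terminal carbon of the former vinyl group (C3) and on the C6 oxygen | C1CCC2CCCC1B2CC[C@@H]1CCC2=C([C@@H](C/C(C)=C/[C@@H](OB3C4CCCC3CCC4)CC(Br)=C)OC2=O)C1(C)C | intermediate (not isolated)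
18 | (1R,6S,10R)-6-hydroxyverticilla-4(20),7E,11-trien-18,10-olide | C=C1CC[C@@H]2CCC3=C([C@@H](C/C(C)=C/[C@@H](O)C1)OC3=O)C2(C)C | intermediate
19 | (1R,6S,10R)-6-acetoxyverticilla-4(20),7E,11-trien-18,10-olide | C=C1CC[C@@H]2CCC3=C([C@@H](C/C(C)=C/[C@@H](OC(C)=O)C1)OC3=O)C2(C)C | target

Total step count: 10. Longest linear sequence: 9 steps (1 → 2 → 7 → 8 → 11 → 13 → 14 → 16 → 18 → 19).

Steps most likely to fail

Step 3. What may go wrong: a second conjugate addition at the other aldehyde terminus, trapping of the Michael adduct as its cyclic hemiacetal or ring closure through the keto ester enol instead of the aldehyde enamine, and erosion of C1 by re-enamination. Fallback: the two bond formations are separated and the dialdehyde is desymmetrised first; it sets out from 2 (and 4) and comes back at 7. Mono-acetalisation of 2 (HC(OMe)3, one equivalent, Amberlyst-15, MeOH, unreacted 2 recycled) should give 5,5-dimethoxy-3,3-dimethylpentanal F1. The same prolinol catalyst should add F1 to 4 to give methyl (5R)-5-formyl-8,8-dimethoxy-6,6-dimethyl-2-oxooctanoate F2, which is isolated. Mild aqueous acid (PPTS, acetone/H2O) then releases 5, and the prolinol catalyst with PhCO2H at rt closes and dehydrates it through 6 to 7.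

Step 9. What may go wrong: oligomerisation, protodeboronation and β-hydride elimination competing with the slow closure of the twelve-membered ring. Fallback: the ring is closed instead at C5–C6 by Nozaki–Hiyama allylation; it sets out from 14 and comes back at 18. The aldehyde of 14 is masked (HC(OMe)3, PPTS, MeOH) as (3R,5S)-3-[(2E)-4,4-dimethoxy-2-methylbut-2-en-1-yl]-5-ethenyl-4,4-dimethyl-4,5,6,7-tetrahydro-2-benzofuran-1(3H)-one F3. Hydroboration of the vinyl group with 9-BBN gives the B-alkyl-9-BBN adduct F4, which is coupled in the same flask with 2-bromoprop-2-en-1-ol (Pd(dppf)Cl2, Cs2CO3, DMF/H2O) to the allylic alcohol (3R,5R)-3-[(2E)-4,4-dimethoxy-2-methylbut-2-en-1-yl]-5-[3-(hydroxymethyl)but-3-en-1-yl]-4,4-dimethyl-4,5,6,7-tetrahydro-2-benzofuran-1(3H)-one F5. Appel bromination (CBr4, PPh3) gives (3R,5S)-5-[3-(bromomethyl)but-3-en-1-yl]-3-[(2E)-4,4-dimethoxy-2-methylbut-2-en-1-yl]-4,4-dimethyl-4,5,6,7-tetrahydro-2-benzofuran-1(3H)-one F6, and aqueous acid unmasks the enal to give (2E)-4-{(3R,5S)-5-[3-(bromomethyl)but-3-en-1-yl]-4,4-dimethyl-1-oxo-1,3,4,5,6,7-hexahydro-2-benzofuran-3-yl}-3-methylbut-2-enal F7. CrCl2 in THF under high dilution should then close the ring to 18. In this fallback the C6 configuration rests on the conformational bias of the macrocyclic transition state and is not secured by a reagent.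

Step 6. What may go wrong: attack of the organoaluminium on the butenolide carbonyl and enolisation at C10 under the Lewis acidic conditions. Fallback: the C6–C9 enal is introduced in one step by a vinylogous Mukaiyama aldol reaction; it sets out from 8 and comes back at 14, bypassing 11 and 13. 3-Methylbut-2-enal is silylated (tBuMe2SiOTf, Et3N, CH2Cl2) to (E)-tert-butyl(dimethyl)[(3-methylbuta-1,3-dien-1-yl)oxy]silane F8. Its γ-selective addition to the C10 aldehyde of 8, promoted by the N-tosyltryptophan-derived B-phenyl oxazaborolidinone (enantiomer chosen for the 10R adduct; EtCN, −78 °C), should give methyl (4S)-4-ethenyl-2-[(1R,3E)-1-hydroxy-3-methyl-5-oxopent-3-en-1-yl]-3,3-dimethylcyclohex-1-ene-1-carboxylate F9, which lactonises (PPTS) to 14.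

Further compounds
F1 | step 3 | 5,5-dimethoxy-3,3-dimethylpentanal | COC(OC)CC(C)(C)CC=O
F2 | step 3 | methyl (5R)-5-formyl-8,8-dimethoxy-6,6-dimethyl-2-oxooctanoate | COC(OC)CC(C)(C)[C@H](C=O)CCC(=O)C(=O)OC
F3 | step 9 | (3R,5S)-3-[(2E)-4,4-dimethoxy-2-methylbut-2-en-1-yl]-5-ethenyl-4,4-dimethyl-4,5,6,7-tetrahydro-2-benzofuran-1(3H)-one | C=C[C@@H]1CCC2=C([C@@H](C/C(C)=C/C(OC)OC)OC2=O)C1(C)C
F4 | step 9 | B-alkyl-9-BBN adduct of F3 (boron on the terminal carbon of the former vinyl group) | C1CCC2CCCC1B2CC[C@@H]1CCC2=C([C@@H](C/C(C)=C/C(OC)OC)OC2=O)C1(C)C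
F5 | step 9 | (3R,5R)-3-[(2E)-4,4-dimethoxy-2-methylbut-2-en-1-yl]-5-[3-(hydroxymethyl)but-3-en-1-yl]-4,4-dimethyl-4,5,6,7-tetrahydro-2-benzofuran-1(3H)-one | OCC(=C)CC[C@@H]1CCC2=C([C@@H](C/C(C)=C/C(OC)OC)OC2=O)C1(C)C
F6 | step 9 | (3R,5S)-5-[3-(bromomethyl)but-3-en-1-yl]-3-[(2E)-4,4-dimethoxy-2-methylbut-2-en-1-yl]-4,4-dimethyl-4,5,6,7-tetrahydro-2-benzofuran-1(3H)-one | BrCC(=C)CC[C@@H]1CCC2=C([C@@H](C/C(C)=C/C(OC)OC)OC2=O)C1(C)C
F7 | step 9 | (2E)-4-{(3R,5S)-5-[3-(bromomethyl)but-3-en-1-yl]-4,4-dimethyl-1-oxo-1,3,4,5,6,7-hexahydro-2-benzofuran-3-yl}-3-methylbut-2-enal | BrCC(=C)CC[C@@H]1CCC2=C([C@@H](C/C(C)=C/C=O)OC2=O)C1(C)C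
F8 | step 6 | (E)-tert-butyl(dimethyl)[(3-methylbuta-1,3-dien-1-yl)oxy]silane | C=C(C)/C=C/O[Si](C)(C)C(C)(C)C
F9 | step 6 | methyl (4S)-4-ethenyl-2-[(1R,3E)-1-hydroxy-3-methyl-5-oxopent-3-en-1-yl]-3,3-dimethylcyclohex-1-ene-1-carboxylate | C=C[C@@H]1CCC(C(=O)OC)=C([C@H](O)C/C(C)=C/C=O)C1(C)C
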